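A steady rate cannot have drawn these curves: it would make the loss at 15.0 h 1.88 times the loss at 8.00 h, and the readings do not show that.

| flask | electrophile | buffer base | buffer acid | solid nucleophile | remark | time |
|---|---|---|---|---|---|---|
| Thursday's | 32 mM | 16 mM (fed, over 12 h) | 1.6 mM | 96 mM | run made earlier |  |
| Sunday's | 32 mM | 16 mM (fed, over 12 h) | 6.4 mM | 96 mM | run made earlier |  |
| Tuesday's | 48 mM | 16 mM (fed, over 12 h) | 3.2 mM | 96 mM | run made earlier |  |
| flask | 32 mM | 16.0 mM (fed, over 12 h) | 3.20 mM | 96.0 mM |  | 12 h |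

| run | time / h | electrophile / % | product / % |
|---|---|---|---|
| Thursday's | 0.833 | 97.8 | 1.0 |
| Thursday's | 2.00 | 99.6 | 1.0 |
| Thursday's | 4.00 | 99.9 | 2.1 |
| Thursday's | 6.00 | 96.6 | 1.8 |
| Thursday's | 8.00 | 95.5 | 5.3 |
| Thursday's | 12.0 | 90.6 | 7.9 |
| Thursday's | 15.0 | 86.6 | 16.4 |
| Sunday's | 0.833 | 100.7 | 0 |
| Sunday's | 2.00 | 99.8 | 0.6 |
| Sunday's | 4.00 | 98.6 | 1.5 |
| Sunday's | 6.00 | 98.0 | 2.1 |
| Sunday's | 8.00 | 95.4 | 3.5 |
| Sunday's | 12.0 | 91.6 | 10.3 |
| Sunday's | 15.0 | 87.4 | 11.5 |
| Tuesday's | 1.00 | 99.4 | 0.1 |
| Tuesday's | 2.00 | 101.6 | 0 |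
| Tuesday's | 4.00 | 99.3 | 0.2 |
| Tuesday's | 8.00 | 96.2 | 4.0 |
| Tuesday's | 15.0 | 88.5 | 12.3 |

(standard deviation of a reading: 1 percentage point)

* part of the electrophile that has reacted at 12 h
* pH of the solution at 12 h

- the analysis behind the earlier runs scatters by 1 percentage point, standard deviation
- at the start none of the solid nucleophile is in solution
- the earlier runs do not show the pH; that part of a forecast is a guess

Averaging electrophile lost and product gained over the earlier runs gives 12.9% at 15.0 h and 4.28% at 8.00 h. That ratio of 3.01 lies nearer the 3.52 of a square law. None of the solid nucleophile is in solution at the start, and if it dissolves steadily and the rate of loss grows in step with what has dissolved, the loss grows with the square of time.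

The electrophile loss at 15.0 h reads 13.4% in Thursday's run, 12.6% in Sunday's with 4.00 times the buffer acid, and 11.5% in Tuesday's with 48 mM of electrophile and 3.2 mM of buffer acid. So we let one time serve them and this flask.

That time is the ramp time, the time in which a loss growing with the square of time would reach the whole electrophile: 41.7 h. Set against the asked 12 h, the square of their ratio gives our reckoning, 8.29%.

The forecast stands higher, at 9% and pH 7.5, holding that the reaction “looks first order in electrophile”. The flask gives 8.95% and pH 6.55.

    solid nucleophile ⇌ nucleophile, rate k1*(cs1 - [nucleophile]) while solid is left; crystals form when [nucleophile] > cs1 (solubility = 28.0 mM, k = 4.90 × 10⁻⁴ /min)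
    buffer acid ⇌ buffer base + acid, settled at all times (K = 6.30 × 10⁻⁷ M)
    electrophile + nucleophile ⇌ acid + product + leaving group (K = 9.00 × 10⁻⁷ M, k = 0.0390 /M/min)
    protonated nucleophile ⇌ nucleophile + acid, settled at all times (K = 1.30 × 10⁻⁵ M)

Read back, this flask has a ramp time of 40.1 h against our 41.7 h. We keep our ramp time for the neighbouring flask with 58 mM of solid nucleophile, 1.81 equiv against 3 here, and it gives 8.28% again. That neighbouring flask gives 8.95%, with 85.0% of its solid nucleophile charge still solid.

The runs were computed on assumed constants; scatter was added.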